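| setting | winter | noon | spring | dawn | dusk |
|---|---|---|---|---|---|
| starting material | 0.600 M | 0.240 M | 0.600 M | 0.600 M | 0.200 M |
| partner | 1.50 M | 1.14 M | 0.750 M | 1.50 M | 0.490 M |
| product |  |  |  | 0.180 M |  |
| time |  |  |  |  | 66 min |

| run | time / min | [product] / M |
|---|---|---|
| winter run | 8.2 | 0.089 |
| winter run | 16 | 0.116 |
| winter run | 25 | 0.137 |
| winter run | 33 | 0.141 |
| winter run | 41 | 0.153 |
| winter run | 50 | 0.154 |
| winter run | 58 | 0.151 |
| winter run | 66 | 0.150 |
| noon run | 8.2 | 0.044 |
| noon run | 16 | 0.057 |
| noon run | 25 | 0.076 |
| noon run | 33 | 0.081 |
| noon run | 41 | 0.088 |
| noon run | 50 | 0.091 |
| noon run | 58 | 0.085 |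
| noon run | 66 | 0.097 |
| spring run | 8.2 | 0.054 |
| spring run | 16 | 0.079 |
| spring run | 25 | 0.094 |
| spring run | 33 | 0.099 |
| spring run | 41 | 0.100 |
| spring run | 50 | 0.112 |
| spring run | 58 | 0.109 |
| spring run | 66 | 0.114 |
| dawn run | 8.2 | 0.267 |
| dawn run | 16 | 0.297 |
| dawn run | 25 | 0.317 |
| dawn run | 33 | 0.319 |
| dawn run | 41 | 0.329 |
| dawn run | 50 | 0.329 |
| dawn run | 58 | 0.331 |
| dawn run | 66 | 0.338 |

(readings scatter by 0.003 M)

* the exponent of [starting material] in the starting rate at the charge of the winter run (at the point where two percent of the starting material have become product) (one fixed amount of product, the same in the runs compared)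
* the exponent of [partner] in the starting rate at the charge of the winter run (at the point where two percent of the starting material have become product)
* product in the dusk run at 66 min, as a share of the starting material charged

- Overall: starting material + partner -> product.
- Constant volume, constant temperature.
- The analysis sees a species whether free or bound.
- An order is taken over about fifteen percent of the charge, up and down.

- A one-step picture has the starting material, the limiting reagent, turning into product until its charge is gone, but the winter run reads 0.150 M at 66 min from a charge of 0.600 M.
- The dawn run, charged with 0.180 M of product, adds 0.158 M by that time, close to the winter figure, so this reckoning sets aside any return from product.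
- The noon run turns a larger share of its charge, 40.4%, than the winter run, 25.0%. This reckoning therefore takes a main path first order in starting material against a loss second order in it, like propagation against bimolecular termination, and so expects an exponent of 1 for starting material.
- Such a pair stalls at c* times the logarithm of (one plus charge over c*). The winter reading at 66 min gives 0.0648 M. This c* is the break-even concentration, the c(starting material) at which main path and loss take it equally fast.
- Before the stall, the factor (one minus exp(−kt)) multiplies charge over c* inside the logarithm. The first winter reading then gives the main path's first-order constant, k = 0.0468 min⁻¹.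
- The spring run, on the same plateau rule, gives c* = 0.0423 M. This reckoning lets c* scale with k and lets k carry the partner, which gives an exponent of partner of 0.616.
- Scaled to the dusk charge, c* is 0.0325 M, and the time rule gives 28.7% of the charge at 66 min.
- The weak link is the spring plateau, since kt there is 2.01, lower than the 3.09 of the winter run, and the spring stall is incomplete; the winter figure is left as it stands. With the time factor put in, spring c* becomes 0.0441 M, the partner exponent 0.557, and the dusk share 30.1%.
- The forecast, reasoning that “Something active is dying with time”, gives 0.47 for starting material, 0.66 for partner and 29% for the dusk run. Its first exponent differs from the 1 reckoned above.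
- The flask gives exponents of 1.0 in starting material and 0.73 in partner, and 28.4% in the dusk run at 66 min, so the forecast parts from it on the first exponent.

    starting material ⇌ intermediate, settled at all times (0.1570)
    intermediate + partner → product (0.5778 M⁻¹ min⁻¹)
    2 partner ⇌ idle reagent dimer, settled at all times (1.310 M⁻¹)
    2 starting material → homo dimer (0.4284 M⁻¹ min⁻¹)

- The dusk run stalls mainly through the conversion of starting material into homo dimer: with that step taken away it gives 71.7% rather than 28.4%. Its charge opens at 6.15 times the break-even concentration reckoned for it, so on that reckoning the homo dimer path starts out faster than the main path. The noon run has a reckoned break-even concentration of 0.0547 M, which gives 0.0887 M at 66 min, where the noon run reads 0.097 M, after 0.085 M at 58 min.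

Readings and results stem from a simulated flask for substances that don't exist; the scatter is artificial.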